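The ten-membered carbocycle (C1–C10) is disconnected at C1–C2. The C1 carbonyl is flanked by fully substituted C10 on one side and a plain CH2 (C2) on the other, so an acyl and an alkyl electrophile can be joined there without creating or epimerising a stereocentre. A single nickel-mediated reductive coupling makes the ketone and closes the ring on a chain that already carries the trans C4–C5 epoxide, the C6–C12 butenolide and all five stereocentres. The precursor is the seco compound with a primary iodide at C2 and a 2-pyridyl thioester at C1. C8 and C13 are silyl ethers; the C13 acetate is added later because an allylic acetate would compete for nickel.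

Key step: step 19

Remark: locants C1–C13 are those of the target skeleton (carbocycle C1–C10, lactone C11 and C12, oxymethyl C13); the CIP label of C6 changes from R to S at step 13 only because substituent priorities change, not the spatial arrangement.

Step 1
Reactants: 1 but-3-yn-1-ol
Product: 2 1-[(but-3-yn-1-yloxy)methyl]-4-methoxybenzene
Conditions: NaH, 4-methoxybenzyl chloride, Bu4NI (cat.), THF/DMF, 0 °C to rt
Reagents that add atoms: 4-methoxybenzyl chloride COc1ccc(CCl)cc1
Why: Williamson etherification of the primary alkoxide with the benzylic chloride should be clean, since the alcohol is far more acidic than the terminal alkyne.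

Step 2
Reactants: 2 1-[(but-3-yn-1-yloxy)methyl]-4-methoxybenzene
Product: 4 (E)-5-[(4-methoxybenzyl)oxy]-3-methylpent-2-en-1-ol, via alkenyldimethylalane 3 (not isolated)
Conditions: AlMe3, Cp2ZrCl2 (cat.), CH2Cl2, 0 °C to rt; then n-BuLi, THF, −78 °C; (CH2O)n, rt; aqueous Rochelle salt
Reagents that add atoms: trimethylaluminium C[Al](C)C; formaldehyde (from paraformaldehyde) C=O
Why: Negishi carboalumination adds methyl and aluminium syn across the alkyne with methyl on the internal carbon, and hydroxymethylation of the derived alanate retains geometry, which fixes the E C4=C5 alkene.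

Step 3
Reactants: 4 (E)-5-[(4-methoxybenzyl)oxy]-3-methylpent-2-en-1-ol
Product: 5 (E)-5-[(4-methoxybenzyl)oxy]-3-methylpent-2-enal
Conditions: MnO2, CH2Cl2, rt
Reagents that add atoms: none
Why: Allylic oxidation with MnO2 is selective for the allylic alcohol and should neither touch the PMB ether nor isomerise the alkene.

Step 4
Reactants: 5 (E)-5-[(4-methoxybenzyl)oxy]-3-methylpent-2-enal; 6 tert-butyldimethyl(prop-2-yn-1-yloxy)silane
Product: 7 (4R,5E)-1-[(tert-butyldimethylsilyl)oxy]-8-[(4-methoxybenzyl)oxy]-6-methyloct-5-en-2-yn-4-ol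
Conditions: (S,S)-ProPhenol (20 mol%), Me2Zn, Ph3PO (cat.), toluene, 0 °C
Reagents that add atoms: none
Why: Zinc–ProPhenol catalysed asymmetric alkynylation of an α,β-unsaturated aldehyde; the dinuclear zinc catalyst shields one aldehyde face, and the ligand antipode is the one whose established sense of induction gives the 6R carbinol (reagent control).

Step 5
Reactants: 7 (4R,5E)-1-[(tert-butyldimethylsilyl)oxy]-8-[(4-methoxybenzyl)oxy]-6-methyloct-5-en-2-yn-4-ol
Product: 8 (2E,4R,5E)-1-[(tert-butyldimethylsilyl)oxy]-2,3-diiodo-8-[(4-methoxybenzyl)oxy]-6-methylocta-2,5-dien-4-ol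
Conditions: I2, NaHCO3, CH2Cl2, rt, dark
Reagents that add atoms: iodine II
Why: Electrophilic anti addition of iodine to the internal alkyne (alkyne diiodination) gives the E vicinal diiodide, whereas addition to the trisubstituted alkene is reversible and unproductive.

Step 6
Reactants: 8 (2E,4R,5E)-1-[(tert-butyldimethylsilyl)oxy]-2,3-diiodo-8-[(4-methoxybenzyl)oxy]-6-methylocta-2,5-dien-4-ol
Product: 9 (1R,2E)-4-[(tert-butyldimethylsilyl)oxy]-2,3-diiodo-1-[(2R,3R)-3-{2-[(4-methoxybenzyl)oxy]ethyl}-3-methyloxiran-2-yl]but-2-en-1-ol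
Conditions: mCPBA, NaHCO3, CH2Cl2, 0 °C
Reagents that add atoms: 3-chloroperoxybenzoic acid O=C(OO)c1cccc(Cl)c1
Why: Hydroxyl-directed peracid epoxidation of the electron-rich C4=C5 alkene; allylic 1,3-strain with the C4 methyl cis to C6 holds H6 in the alkene plane, so oxygen is delivered syn to the hydroxyl and the threo (4R,5R) epoxide should form, the diiodoalkene being too electron-poor to react.

Step 7
Reactants: 9 (1R,2E)-4-[(tert-butyldimethylsilyl)oxy]-2,3-diiodo-1-[(2R,3R)-3-{2-[(4-methoxybenzyl)oxy]ethyl}-3-methyloxiran-2-yl]but-2-en-1-ol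
Product: 10 (5R)-3-{[(tert-butyldimethylsilyl)oxy]methyl}-4-iodo-5-[(2R,3R)-3-{2-[(4-methoxybenzyl)oxy]ethyl}-3-methyloxiran-2-yl]furan-2(5H)-one
Conditions: Pd(PPh3)4 (5 mol%), CO (1 atm), K2CO3, THF, 40 °C
Reagents that add atoms: carbon monoxide [C-]#[O+]
Why: Palladium-catalysed cyclocarbonylation of a Z γ-iodoallylic alcohol: oxidative addition at the C11 iodide (cis to the C6 hydroxyl and less hindered), CO insertion and capture of the acylpalladium by the hydroxyl close the butenolide, while an acylpalladium at C7 could only give a strained four-membered lactone.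

Step 8
Reactants: 11 (R)-citramalic acid
Product: 12 [(4R)-2,2,4-trimethyl-5-oxo-1,3-dioxolan-4-yl]acetic acid
Conditions: 2,2-dimethoxypropane, TsOH (cat.), rt
Reagents that add atoms: 2,2-dimethoxypropane COC(C)(C)OC
Why: Acid-catalysed transketalisation ties the α-hydroxy acid into the five-membered dioxolanone and leaves the CH2CO2H group free, which differentiates the two carboxyls without touching the quaternary centre (future C10).

Step 9
Reactants: 12 [(4R)-2,2,4-trimethyl-5-oxo-1,3-dioxolan-4-yl]acetic acid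
Product: 14 N-methoxy-N-methyl-2-[(4R)-2,2,4-trimethyl-5-oxo-1,3-dioxolan-4-yl]acetamide, via acyl imidazolide 13 (not isolated)
Conditions: 1,1'-carbonyldiimidazole, CH2Cl2, 0 °C to rt; then MeNHOMe·HCl
Reagents that add atoms: N,O-dimethylhydroxylamine hydrochloride CNOC.Cl; 1,1'-carbonyldiimidazole O=C(n1ccnc1)n1ccnc1 (imidazolyl group of 13 only)
Why: Amide coupling through the acyl imidazolide under neutral conditions that leave the dioxolanone intact.

Step 10
Reactants: 14 N-methoxy-N-methyl-2-[(4R)-2,2,4-trimethyl-5-oxo-1,3-dioxolan-4-yl]acetamide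
Product: 15 allyl (2R)-2-hydroxy-4-[methoxy(methyl)amino]-2-methyl-4-oxobutanoate
Conditions: allyl alcohol, K2CO3 (cat.), rt
Reagents that add atoms: allyl alcohol C=CCO
Why: Base-catalysed alcoholysis of the activated dioxolanone (transesterification with loss of acetone) gives the allyl ester and the tertiary alcohol, the amide being inert.

Step 11
Reactants: 15 allyl (2R)-2-hydroxy-4-[methoxy(methyl)amino]-2-methyl-4-oxobutanoate
Product: 16 allyl (2R)-2-acetoxy-4-[methoxy(methyl)amino]-2-methyl-4-oxobutanoate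
Conditions: Ac2O, DMAP, Et3N, CH2Cl2, rt
Reagents that add atoms: acetic anhydride CC(=O)OC(C)=O
Why: DMAP-catalysed acylation (nucleophilic catalysis) of the tertiary α-hydroxy ester installs the C10 acetate on a small, robust molecule.

Step 12
Reactants: 16 allyl (2R)-2-acetoxy-4-[methoxy(methyl)amino]-2-methyl-4-oxobutanoate
Product: 17 allyl (2R)-2-acetoxy-2-methyl-4-oxobutanoate
Conditions: i-Bu2AlH (1.05 equiv), THF, −78 °C; aqueous Rochelle salt
Reagents that add atoms: none
Why: Partial reduction of the N-methoxy-N-methylamide through its chelated aluminium hemiaminal releases the aldehyde only on work-up, and at −78 °C with one equivalent the hindered acetate and the neopentyl-type allyl ester should survive.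

Step 13
Reactants: 10 (5R)-3-{[(tert-butyldimethylsilyl)oxy]methyl}-4-iodo-5-[(2R,3R)-3-{2-[(4-methoxybenzyl)oxy]ethyl}-3-methyloxiran-2-yl]furan-2(5H)-one; 17 allyl (2R)-2-acetoxy-2-methyl-4-oxobutanoate
Product: 18 seco alcohol (4R,5R,6S,8S,10R): butenolide carrying at C7 the chain CH(OH)(C8)–CH2–C(CH3)(OAc)(C10)–CO2-allyl (C1), with C13 OTBS, C2 OPMB and a free 8S hydroxyl
Conditions: CrCl2, chiral oxazoline–sulfonamide ligand (enantiomer giving 8S), Et3N, NiCl2 (cat.), THF, rt
Reagents that add atoms: none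
Why: Nozaki–Hiyama–Kishi coupling: zerovalent nickel inserts into the activated β-iodoenoate carbon–iodine bond at C7, transmetalation gives an alkenylchromium species that adds only to the aldehyde, and the sulfonamide ligand on trivalent chromium selects the aldehyde face to set 8S.

Step 14
Reactants: 18 seco alcohol (4R,5R,6S,8S,10R)
Product: 19 seco bis-silyl ether: as 18 with C8 OTBS
Conditions: TBSOTf, 2,6-lutidine, CH2Cl2, −78 °C
Reagents that add atoms: tert-butyldimethylsilyl triflate CC(C)(C)[Si](C)(C)OS(=O)(=O)C(F)(F)F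
Why: Silylation of the secondary allylic alcohol with the silyl triflate is fast at low temperature and forestalls lactonisation onto the C1 ester or acetyl migration from C10.

Step 15
Reactants: 19 seco bis-silyl ether
Product: 20 seco acid: as 19 with a free C1 carboxylic acid
Conditions: Pd(PPh3)4 (5 mol%), morpholine, THF, rt
Reagents that add atoms: none
Why: Tsuji–Trost deallylation (allyl transfer to morpholine) frees the acid under neutral conditions that spare epoxide, lactone, acetate and silyl ethers; no allylic acetate is present to compete.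

Step 16
Reactants: 20 seco acid
Product: 21 seco thioester: as 20 with C1 as S-(pyridin-2-yl) thioester
Conditions: 2,2'-dipyridyl disulfide, PPh3, CH2Cl2, rt
Reagents that add atoms: 2,2'-dipyridyl disulfide c1ccc(SSc2ccccn2)nc1
Why: Mukaiyama redox condensation: the acyloxyphosphonium intermediate is captured by pyridine-2-thiolate, giving the activated thioester without added base.

Step 17
Reactants: 21 seco thioester
Product: 22 seco alcohol-thioester: as 21 with a free C2 primary alcohol
Conditions: DDQ, CH2Cl2/pH 7 buffer, 0 °C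
Reagents that add atoms: none
Why: Oxidative PMB cleavage by DDQ is selective for the electron-rich benzyl ether and proceeds at neutral pH.

Step 18
Reactants: 22 seco alcohol-thioester
Product: 23 seco iodide (4R,5R,6S,8S,10R): C2 primary iodide, C1 S-(pyridin-2-yl) thioester, C8 and C13 OTBS, C10 OAc
Conditions: I2, PPh3, imidazole, CH2Cl2, 0 °C
Reagents that add atoms: iodine II
Why: Appel-type iodination of the primary alcohol through the alkoxyphosphonium salt and SN2 displacement by iodide; a short reaction at 0 °C should spare the hindered tertiary thioester.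

Step 19
Reactants: 23 seco iodide
Product: 24 (4R,5R,6S,8S,10R)-10-acetoxy-8,13-bis[(tert-butyldimethylsilyl)oxy]-4,5-epoxy-1-oxogermacr-7(11)-en-12,6-olide
Conditions: NiCl2(dme) (30 mol%), 4,4'-di-tert-butyl-2,2'-bipyridine (33 mol%), Mn powder (3 equiv), DMA/THF, rt, syringe-pump addition of 23 over 12 h to a final 0.001 mol/L
Reagents that add atoms: none
Why: Proposed new method: zerovalent nickel–bipyridine adds oxidatively to the C1–S bond of the 2-pyridyl thioester (helped by pyridine nitrogen coordination) to give an acylnickel species; after reduction by manganese, iodine-atom abstraction at C2 gives the primary alkyl radical, which is captured at the acylnickel centre of the same molecule, and reductive elimination forms the C1–C2 ketone bond. The closest known reaction type is the intermolecular nickel-catalysed reductive coupling of alkyl iodides with 2-pyridyl thioesters or acid chlorides to give ketones. The ten-membered carbocycle is closed by this one bond: radical capture forms an eleven-membered acyl(alkyl)nickelacycle that contracts to the ring on reductive elimination, with the trans epoxide and the planar butenolide acting as turn elements. No stereocentre is formed; C10 is quaternary and cannot epimerise, and C2 ends as a methylene. The step needs chemoselective insertion into the thioester, secured because it is the only activated acyl group and C13 is a silyl ether, not an allylic acetate. Ring closure must outrun dimerisation, hydrodeiodination and β-hydride loss, which slow addition at high dilution favours; the C2 radical is one methylene removed from the oxirane carbon so epoxide scission is unavailable, and the trans epoxide forbids six-membered cyclisation onto C7.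

Step 20
Reactants: 24 bis-silyl macrocycle
Product: 25 (4R,5R,6S,8S,10R)-10-acetoxy-4,5-epoxy-8,13-dihydroxy-1-oxogermacr-7(11)-en-12,6-olide
Conditions: HF·pyridine, pyridine, THF, 0 °C to rt
Reagents that add atoms: none
Why: Fluoride-mediated cleavage of both silyl ethers under buffered, mildly acidic conditions avoids base-induced opening of the epoxide from C6.

Step 21
Reactants: 25 diol
Product: 26 (4R,5R,6S,8S,10R)-10,13-diacetoxy-4,5-epoxy-8-hydroxy-1-oxogermacr-7(11)-en-12,6-olide
Conditions: AcCl (1.05 equiv), 2,4,6-collidine, CH2Cl2, −78 °C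
Reagents that add atoms: acetyl chloride CC(=O)Cl
Why: Kinetically selective acetylation of the primary allylic C13 alcohol over the hindered secondary C8 alcohol with a hindered pyridine base at low temperature.

Step 22
Reactants: 26 C13 acetate
Product: 27 glaucolide A
Conditions: methacrylic anhydride, DMAP (cat.), Et3N, CH2Cl2, 0 °C
Reagents that add atoms: methacrylic anhydride C=C(C)C(=O)OC(=O)C(C)=C
Why: DMAP-catalysed acylation of the remaining C8 alcohol proceeds with retention at C8 and gives the methacrylate of the target.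

Compound list
1 | but-3-yn-1-ol | C#CCCO | starting material
2 | 1-[(but-3-yn-1-yloxy)methyl]-4-methoxybenzene | C#CCCOCc1ccc(OC)cc1 | intermediate
3 | (E)-{4-[(4-methoxybenzyl)oxy]-2-methylbut-1-en-1-yl}dimethylalane | COc1ccc(COCC/C(C)=C/[Al](C)C)cc1 | intermediate (not isolated)
4 | (E)-5-[(4-methoxybenzyl)oxy]-3-methylpent-2-en-1-ol | COc1ccc(COCC/C(C)=C/CO)cc1 | intermediate
5 | (E)-5-[(4-methoxybenzyl)oxy]-3-methylpent-2-enal | COc1ccc(COCC/C(C)=C/C=O)cc1 | intermediate
6 | tert-butyldimethyl(prop-2-yn-1-yloxy)silane | C#CCO[Si](C)(C)C(C)(C)C | starting material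
7 | (4R,5E)-1-[(tert-butyldimethylsilyl)oxy]-8-[(4-methoxybenzyl)oxy]-6-methyloct-5-en-2-yn-4-ol | COc1ccc(COCC/C(C)=C/[C@@H](O)C#CCO[Si](C)(C)C(C)(C)C)cc1 | intermediate
8 | (2E,4R,5E)-1-[(tert-butyldimethylsilyl)oxy]-2,3-diiodo-8-[(4-methoxybenzyl)oxy]-6-methylocta-2,5-dien-4-ol | COc1ccc(COCC/C(C)=C/[C@@H](O)/C(I)=C(\I)CO[Si](C)(C)C(C)(C)C)cc1 | intermediate
9 | (1R,2E)-4-[(tert-butyldimethylsilyl)oxy]-2,3-diiodo-1-[(2R,3R)-3-{2-[(4-methoxybenzyl)oxy]ethyl}-3-methyloxiran-2-yl]but-2-en-1-ol | COc1ccc(COCC[C@@]2(C)O[C@@H]2[C@@H](O)/C(I)=C(\I)CO[Si](C)(C)C(C)(C)C)cc1 | intermediate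
10 | (5R)-3-{[(tert-butyldimethylsilyl)oxy]methyl}-4-iodo-5-[(2R,3R)-3-{2-[(4-methoxybenzyl)oxy]ethyl}-3-methyloxiran-2-yl]furan-2(5H)-one | COc1ccc(COCC[C@@]2(C)O[C@@H]2[C@H]2OC(=O)C(CO[Si](C)(C)C(C)(C)C)=C2I)cc1 | intermediate
11 | (R)-citramalic acid | C[C@@](O)(CC(=O)O)C(=O)O | starting material
12 | [(4R)-2,2,4-trimethyl-5-oxo-1,3-dioxolan-4-yl]acetic acid | C[C@]1(CC(=O)O)OC(C)(C)OC1=O | intermediate
13 | 1-{[(4R)-2,2,4-trimethyl-5-oxo-1,3-dioxolan-4-yl]acetyl}-1H-imidazole | C[C@]1(CC(=O)n2ccnc2)OC(C)(C)OC1=O | intermediate (not isolated)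
14 | N-methoxy-N-methyl-2-[(4R)-2,2,4-trimethyl-5-oxo-1,3-dioxolan-4-yl]acetamide | C[C@]1(CC(=O)N(C)OC)OC(C)(C)OC1=O | intermediate
15 | allyl (2R)-2-hydroxy-4-[methoxy(methyl)amino]-2-methyl-4-oxobutanoate | C[C@@](O)(CC(=O)N(C)OC)C(=O)OCC=C | intermediate
16 | allyl (2R)-2-acetoxy-4-[methoxy(methyl)amino]-2-methyl-4-oxobutanoate | C[C@@](OC(C)=O)(CC(=O)N(C)OC)C(=O)OCC=C | intermediate
17 | allyl (2R)-2-acetoxy-2-methyl-4-oxobutanoate | C[C@@](OC(C)=O)(CC=O)C(=O)OCC=C | intermediate
18 | seco alcohol (4R,5R,6S,8S,10R): C1 allyl ester, C10 OAc, C8 OH, C13 OTBS, C2 OPMB | COc1ccc(COCC[C@@]2(C)O[C@@H]2[C@H]2OC(=O)C(CO[Si](C)(C)C(C)(C)C)=C2[C@@H](O)C[C@@](C)(OC(C)=O)C(=O)OCC=C)cc1 | intermediate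
19 | seco bis-silyl ether: as 18 with C8 OTBS | COc1ccc(COCC[C@@]2(C)O[C@@H]2[C@H]2OC(=O)C(CO[Si](C)(C)C(C)(C)C)=C2[C@@H](O[Si](C)(C)C(C)(C)C)C[C@@](C)(OC(C)=O)C(=O)OCC=C)cc1 | intermediate
20 | seco acid: as 19 with C1 CO2H | COc1ccc(COCC[C@@]2(C)O[C@@H]2[C@H]2OC(=O)C(CO[Si](C)(C)C(C)(C)C)=C2[C@@H](O[Si](C)(C)C(C)(C)C)C[C@@](C)(OC(C)=O)C(=O)O)cc1 | intermediate
21 | seco thioester: as 20 with C1 S-(pyridin-2-yl) thioester | COc1ccc(COCC[C@@]2(C)O[C@@H]2[C@H]2OC(=O)C(CO[Si](C)(C)C(C)(C)C)=C2[C@@H](O[Si](C)(C)C(C)(C)C)C[C@@](C)(OC(C)=O)C(=O)Sc2ccccn2)cc1 | intermediate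
22 | seco alcohol-thioester: as 21 with C2 OH | OCC[C@@]1(C)O[C@@H]1[C@H]1OC(=O)C(CO[Si](C)(C)C(C)(C)C)=C1[C@@H](O[Si](C)(C)C(C)(C)C)C[C@@](C)(OC(C)=O)C(=O)Sc1ccccn1 | intermediate
23 | seco iodide: C2 iodide, C1 S-(pyridin-2-yl) thioester, C8 and C13 OTBS, C10 OAc | ICC[C@@]1(C)O[C@@H]1[C@H]1OC(=O)C(CO[Si](C)(C)C(C)(C)C)=C1[C@@H](O[Si](C)(C)C(C)(C)C)C[C@@](C)(OC(C)=O)C(=O)Sc1ccccn1 | intermediate (key-step precursor)
24 | (4R,5R,6S,8S,10R)-10-acetoxy-8,13-bis[(tert-butyldimethylsilyl)oxy]-4,5-epoxy-1-oxogermacr-7(11)-en-12,6-olide | CC(C)(C)[Si](C)(C)O[C@H]1C[C@@](C)(OC(C)=O)C(=O)CC[C@@]2(C)O[C@@H]2[C@H]2OC(=O)C(CO[Si](C)(C)C(C)(C)C)=C12 | intermediate (key-step product)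
25 | (4R,5R,6S,8S,10R)-10-acetoxy-4,5-epoxy-8,13-dihydroxy-1-oxogermacr-7(11)-en-12,6-olide | O[C@H]1C[C@@](C)(OC(C)=O)C(=O)CC[C@@]2(C)O[C@@H]2[C@H]2OC(=O)C(CO)=C12 | intermediate
26 | (4R,5R,6S,8S,10R)-10,13-diacetoxy-4,5-epoxy-8-hydroxy-1-oxogermacr-7(11)-en-12,6-olide | O[C@H]1C[C@@](C)(OC(C)=O)C(=O)CC[C@@]2(C)O[C@@H]2[C@H]2OC(=O)C(COC(C)=O)=C12 | intermediate
27 | glaucolide A | C=C(C)C(=O)O[C@H]1C[C@@](C)(OC(C)=O)C(=O)CC[C@@]2(C)O[C@@H]2[C@H]2OC(=O)C(COC(C)=O)=C12 | target

Total step count: 22. Longest linear sequence: 17 (steps 1–7, then 13–22); steps 8–12 are the side branch to aldehyde 17.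

Steps most likely to fail

1. Step 19 (proposed new method). Intermolecular coupling, hydrodeiodination or β-hydride loss from the alkylnickel may outrun the entropically costly ten-membered closure, or the hindered acylnickel may lose CO. Fallback with known chemistry, a palladium-catalysed Fukuyama coupling of a preformed organozinc: it sets out from acid 20 and returns at 24. Carbodiimide-mediated condensation of 20 with ethanethiol should give the S-ethyl thioester F1. DDQ then removes the PMB group to give the primary alcohol F2, and Appel-type iodination gives the iodide F3. Zinc insertion (activated zinc dust, LiCl, THF) gives the alkylzinc iodide F4 (not isolated). Slow addition of F4 to PdCl2(PPh3)2 in toluene/THF at high dilution should join C2 to the thioester carbon and deliver 24.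

2. Step 7. Palladium may insert into the C7 iodide instead of the C11 iodide, or re-enter the product vinyl iodide, diverting material to oligomeric esters. Fallback in which the lactone carbonyl comes from an ynoate ester and no CO is used: it sets out from enal 5 and returns at 19. The same zinc–ProPhenol alkynylation with methyl propiolate should give the γ-hydroxy ynoate F5, and directed mCPBA epoxidation the epoxy alcohol F6. Pd(PPh3)4-catalysed syn addition of hexamethylditin across the ynoate, with spontaneous lactonisation, gives the 3,4-bis(trimethylstannyl)butenolide F7, and iododestannylation with I2 gives the 3,4-diiodobutenolide F8. Nozaki–Hiyama–Kishi coupling with aldehyde 17 at the more electrophilic C7 iodide gives the C11-iodo alcohol F9. Stille coupling with (tributylstannyl)methanol installs C13 to give the diol F10, and double silylation with TBSOTf returns to 19.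

3. Step 13. Facial discrimination at the aldehyde may be poor, giving C8 epimers, and a slow coupling leaves time for acetate elimination from the β-acetoxy aldehyde or for lactonisation of the chromium alkoxide onto the C1 ester. Fallback that moves C8 control to a reagent-controlled ketone reduction: it sets out from 10 and 17 and returns at 18. Ligand-free coupling (CrCl2, NiCl2 cat., DMSO) gives the C8-epimeric alcohols F11. Dess–Martin oxidation gives the C8 ketone F12, and Corey–Bakshi–Shibata reduction with the (R)-oxazaborolidine and catecholborane should set 8S and return to 18.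

Further compounds
F1 | step 19 | S-ethyl thioester analogue of 21 (C1 COSEt, C2 OPMB) | COc1ccc(COCC[C@@]2(C)O[C@@H]2[C@H]2OC(=O)C(CO[Si](C)(C)C(C)(C)C)=C2[C@@H](O[Si](C)(C)C(C)(C)C)C[C@@](C)(OC(C)=O)C(=O)SCC)cc1
F2 | step 19 | C2 alcohol of F1 | OCC[C@@]1(C)O[C@@H]1[C@H]1OC(=O)C(CO[Si](C)(C)C(C)(C)C)=C1[C@@H](O[Si](C)(C)C(C)(C)C)C[C@@](C)(OC(C)=O)C(=O)SCC
F3 | step 19 | C2 iodide of F1 | ICC[C@@]1(C)O[C@@H]1[C@H]1OC(=O)C(CO[Si](C)(C)C(C)(C)C)=C1[C@@H](O[Si](C)(C)C(C)(C)C)C[C@@](C)(OC(C)=O)C(=O)SCC
F4 | step 19 | C2 alkylzinc iodide from F3 (not isolated) | I[Zn]CC[C@@]1(C)O[C@@H]1[C@H]1OC(=O)C(CO[Si](C)(C)C(C)(C)C)=C1[C@@H](O[Si](C)(C)C(C)(C)C)C[C@@](C)(OC(C)=O)C(=O)SCC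
F5 | step 7 | methyl (4R,5E)-4-hydroxy-8-[(4-methoxybenzyl)oxy]-6-methyloct-5-en-2-ynoate | COc1ccc(COCC/C(C)=C/[C@@H](O)C#CC(=O)OC)cc1
F6 | step 7 | methyl (4S)-4-hydroxy-4-[(2R,3R)-3-{2-[(4-methoxybenzyl)oxy]ethyl}-3-methyloxiran-2-yl]but-2-ynoate | COc1ccc(COCC[C@@]2(C)O[C@@H]2[C@@H](O)C#CC(=O)OC)cc1
F7 | step 7 | (5R)-5-[(2R,3R)-3-{2-[(4-methoxybenzyl)oxy]ethyl}-3-methyloxiran-2-yl]-3,4-bis(trimethylstannyl)furan-2(5H)-one | COc1ccc(COCC[C@@]2(C)O[C@@H]2[C@H]2OC(=O)C([Sn](C)(C)C)=C2[Sn](C)(C)C)cc1
F8 | step 7 | (5R)-3,4-diiodo-5-[(2R,3R)-3-{2-[(4-methoxybenzyl)oxy]ethyl}-3-methyloxiran-2-yl]furan-2(5H)-one | COc1ccc(COCC[C@@]2(C)O[C@@H]2[C@H]2OC(=O)C(I)=C2I)cc1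
F9 | step 7 | C11-iodo analogue of 18 (iodine on C11 in place of CH2OTBS, 8S hydroxyl) | COc1ccc(COCC[C@@]2(C)O[C@@H]2[C@H]2OC(=O)C(I)=C2[C@@H](O)C[C@@](C)(OC(C)=O)C(=O)OCC=C)cc1
F10 | step 7 | C8,C13 diol analogue of 18 (free C13 hydroxyl) | COc1ccc(COCC[C@@]2(C)O[C@@H]2[C@H]2OC(=O)C(CO)=C2[C@@H](O)C[C@@](C)(OC(C)=O)C(=O)OCC=C)cc1
F11 | step 13 | C8-epimeric mixture of 18 | COc1ccc(COCC[C@@]2(C)O[C@@H]2[C@H]2OC(=O)C(CO[Si](C)(C)C(C)(C)C)=C2C(O)C[C@@](C)(OC(C)=O)C(=O)OCC=C)cc1
F12 | step 13 | C8 ketone derived from 18 | COc1ccc(COCC[C@@]2(C)O[C@@H]2[C@H]2OC(=O)C(CO[Si](C)(C)C(C)(C)C)=C2C(=O)C[C@@](C)(OC(C)=O)C(=O)OCC=C)cc1
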